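**Retrosynthetic overview**
1. The target is the 8-O-(E)-p-coumaroyl ester of a bulnesol-type guai-1(10)-ene-8,11-diol; the ester is attached last (C8–O acylation with (E)-4-acetoxycinnamic acid, then release of the phenol).
2. Key disconnection: the tetrasubstituted C1=C10 olefin and with it ring B (seven-membered: C1, C5–C10), then C2=C3 and ring A (five-membered: C1–C5), both in one relay ene–yne–ene metathesis of an acyclic dienyne; the extra C2=C3 olefin is removed afterwards with diimide.
3. Enabling feature: C1=C10 is endocyclic in ring B but exocyclic to ring A, and the ring-fusion carbon C1 carries C2. C1≡C2 can therefore be an alkyne flanked by a C10 alkylidene precursor and a C3 olefin, and C5, being propargylic, cannot epimerize.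
4. Dienyne: C8 from ethyl (R)-4-chloro-3-hydroxybutanoate, C7 by Fráter–Seebach-type Michael addition, C4 and C5 by Ireland–Claisen rearrangement with chirality transfer, the alkyne by homologation of a δ-lactol.
5. Ring order: ring B first, ring A second, in the same operation.

Key step: step 12

Remark: atoms are numbered as in guaiane (C1/C5 ring fusion, C4 and C10 methyl-bearing, C7 bearing C11, C8 bearing the ester oxygen); but-2-yn-1-ol, ethyl (R)-4-chloro-3-hydroxybutanoate, pent-3-yn-2-one and (E)-4-acetoxycinnamic acid are taken as commercial.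

**Route**

Step 1
Reactants: 1 but-2-yn-1-ol
Product: 3 (Z)-3-iodobut-2-en-1-ol, via sodium alkenylaluminate 2 (not isolated)
Conditions: NaAlH2(OCH2CH2OCH3)2, THF, 0 °C to rt; then I2, −78 °C
Reagents that add atoms: iodine, II
Why: The alkoxide-bound aluminium hydride adds hydride to C2 and aluminium to C3 in an anti hydroalumination that closes the five-membered chelate 2, and iodinolysis with retention gives the Z-iodide with iodine cis to the CH2OH arm (hydroalumination–iodination of a propargylic alcohol).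

Step 2
Reactants: 3 (Z)-3-iodobut-2-en-1-ol
Product: 4 allyl (Z)-3-iodobut-2-enyl ether
Conditions: NaH, THF, 0 °C; allyl bromide, rt
Reagents that add atoms: allyl bromide, C=CCBr
Why: Williamson etherification installs the terminal olefin that later acts as the relay arm, and the vinyl iodide is inert to NaH at this temperature.

Step 3
Reactants: 5 ethyl (R)-4-chloro-3-hydroxybutanoate
Product: 6 ethyl (R)-3,4-epoxybutanoate
Conditions: Ag2O, 1,2-dimethoxyethane, reflux
Reagents that add atoms: none
Why: Ag2O promotes intramolecular Williamson-type displacement of chloride by the hydroxyl under non-basic conditions, which avoids elimination to the crotonate and leaves the stereocentre (not a reacting atom) unchanged.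

Step 4
Reactants: 4 allyl (Z)-3-iodobut-2-enyl ether; 6 ethyl (R)-3,4-epoxybutanoate
Product: 8 ethyl (3S,5Z)-7-(allyloxy)-3-hydroxy-5-methylhept-5-enoate, via alkenylmagnesium chloride 7 (not isolated)
Conditions: 4, i-PrMgCl·LiCl, THF, 0 °C to rt; then CuI (10 mol %), 6, −30 °C
Reagents that add atoms: none
Why: Iodine–magnesium exchange proceeds with retention of the olefin geometry and the copper-catalysed Grignard opening attacks only the unsubstituted epoxide carbon, so the carbinol centre keeps its spatial arrangement (descriptor S by priority change) and the ester survives at low temperature.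

Step 5
Reactants: 9 pent-3-yn-2-one
Product: 10 (S)-pent-3-yn-2-ol
Conditions: RuCl[(S,S)-TsDPEN](p-cymene) (0.5 mol %), i-PrOH, rt
Reagents that add atoms: none
Why: Noyori asymmetric transfer hydrogenation of the ynone, in which the (S,S)-diamine ligand directs hydride to the face that gives the (S)-propargylic alcohol.

Step 6
Reactants: 10 (S)-pent-3-yn-2-ol
Product: 11 (2S,3Z)-pent-3-en-2-ol
Conditions: H2 (1 atm), Pd/CaCO3 poisoned with Pb(OAc)2, quinoline, pentane, 0 °C
Reagents that add atoms: none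
Why: Lindlar semihydrogenation adds hydrogen syn to the alkyne and stops at the Z-olefin without touching the carbinol centre.

Step 7
Reactants: 11 (2S,3Z)-pent-3-en-2-ol
Product: 12 (2S,3Z)-pent-3-en-2-yl acrylate
Conditions: acryloyl chloride, NEt3, CH2Cl2, −20 °C
Reagents that add atoms: acryloyl chloride, C=CC(Cl)=O
Why: Standard O-acylation of the secondary allylic alcohol with retention at the carbinol carbon.

Step 8
Reactants: 8 ethyl (3S,5Z)-7-(allyloxy)-3-hydroxy-5-methylhept-5-enoate; 12 (2S,3Z)-pent-3-en-2-yl acrylate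
Product: 17 (2S,4S,5S,7Z)-9-(allyloxy)-4-(ethoxycarbonyl)-7-methyl-2-[(2S,3E)-pent-3-en-2-yl]-5-(triethylsilyloxy)non-7-enoic acid, via dilithium dianion 13 (not isolated), via dilithium enolate alkoxide 14 (not isolated), via bis-silyl ketene acetal 15 (not isolated), via triethylsilyl ester 16 (not isolated)
Conditions: LiN(i-Pr)2 (2.2 equiv), THF, −78 to −20 °C; 12, −78 °C; Et3SiCl, NEt3, −78 to 40 °C; aq. NH4Cl
Reagents that add atoms: chlorotriethylsilane, CC[Si](Cl)(CC)CC
Why: Fráter–Seebach-type conjugate addition of the chelated dianion to the s-cis acrylate should set C7 anti to the C8 oxygen and deliver the Z(O) ester enolate regiospecifically at C5, which after O-silylation undergoes Ireland–Claisen rearrangement through a chair with the carbinol methyl equatorial and the Z-olefin methyl axial, so that chirality transfer from the (S)-carbinol fixes C4 and the enolate geometry fixes C5 (4S,5S, anti), the new propenyl olefin being E.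

Step 9
Reactants: 17 (2S,4S,5S,7Z)-9-(allyloxy)-4-(ethoxycarbonyl)-7-methyl-2-[(2S,3E)-pent-3-en-2-yl]-5-(triethylsilyloxy)non-7-enoic acid
Product: 20 (3S,5S,6S)-6-[(2Z)-4-(allyloxy)-2-methylbut-2-enyl]-5-(2-hydroxypropan-2-yl)-3-[(2S,3E)-pent-3-en-2-yl]tetrahydropyran-2-one, via silyl ether hydroxy acid 18 (not isolated), via dihydroxy acid 19 (not isolated)
Conditions: MeMgBr (6 equiv), THF, 0 °C to rt; then 1 M HCl, THF, rt
Reagents that add atoms: methylmagnesium bromide, C[Mg]Br
Why: Double Grignard addition to the ethyl ester (the magnesium carboxylate does not react) builds the C11 carbinol, and acid then removes the silyl ether and closes the six-membered lactone on the secondary C8 hydroxyl without touching a stereocentre.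

Step 10
Reactants: 20 (3S,5S,6S)-6-[(2Z)-4-(allyloxy)-2-methylbut-2-enyl]-5-(2-hydroxypropan-2-yl)-3-[(2S,3E)-pent-3-en-2-yl]tetrahydropyran-2-one
Product: 21 (3S,5S,6S)-6-[(2Z)-4-(allyloxy)-2-methylbut-2-enyl]-5-(2-hydroxypropan-2-yl)-3-[(2S,3E)-pent-3-en-2-yl]tetrahydropyran-2-ol
Conditions: i-Bu2AlH (2.2 equiv), CH2Cl2, −78 °C; aq. potassium sodium tartrate
Reagents that add atoms: none
Why: Partial reduction of the lactone at low temperature stops at the aluminium hemiacetal, which gives the lactol on work-up (the extra equivalent is consumed by the tertiary hydroxyl).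

Step 11
Reactants: 21 (3S,5S,6S)-6-[(2Z)-4-(allyloxy)-2-methylbut-2-enyl]-5-(2-hydroxypropan-2-yl)-3-[(2S,3E)-pent-3-en-2-yl]tetrahydropyran-2-ol
Product: 22 (3S,4S,6Z)-8-(allyloxy)-3-[(2S,3S,4E)-2-ethynyl-3-methylhex-4-enyl]-2,6-dimethyloct-6-ene-2,4-diol
Conditions: dimethyl (1-diazo-2-oxopropyl)phosphonate, K2CO3, MeOH, 0 °C to rt
Reagents that add atoms: dimethyl (1-diazo-2-oxopropyl)phosphonate, COP(=O)(OC)C(=[N+]=[N-])C(C)=O
Why: Ohira–Bestmann (Seyferth–Gilbert) homologation converts the masked C1 aldehyde into the terminal alkyne under mildly basic conditions chosen to avoid epimerisation at C5, and the ring opening frees the C8 hydroxyl.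

Step 12
Reactants: 22 (3S,4S,6Z)-8-(allyloxy)-3-[(2S,3S,4E)-2-ethynyl-3-methylhex-4-enyl]-2,6-dimethyloct-6-ene-2,4-diol
Product: 23 (3S,3aS,5S,6S)-5-(2-hydroxypropan-2-yl)-3,8-dimethyl-3,3a,4,5,6,7-hexahydroazulen-6-ol
Conditions: second-generation Grubbs catalyst (10 mol %), CH2Cl2 (0.002 M), 40 °C, argon
Reagents that add atoms: none
Why: The catalyst loads at the only unhindered terminal olefin (the allyl ether), and relay ring-closing metathesis expels 2,5-dihydrofuran and leaves the ruthenium alkylidene on C10. This alkylidene adds to the tethered terminal alkyne in the exo mode (carbene carbon to the proximal alkyne carbon C1), which forms the tetrasubstituted C1=C10 bond and closes ring B as a seven-membered ring by enyne metathesis, the metal passing to C2 as a vinylcarbene. Ring A then closes as a five-membered ring by ordinary olefin ring-closing metathesis of this carbene with the C3 propenyl olefin, which releases an ethylidene that leaves as propene in the next turnover. The closest known reaction type is relay-initiated ene–yne–ene (dienyne) ring-closing metathesis to fused bicyclic 1,3-dienes. No stereocentre is created, and C4, C5, C7 and C8 are not touched under the neutral conditions. The step needs site-selective initiation and ring B before ring A: the relay arm, the low reactivity of the internal propenyl and trisubstituted olefins, the lack of a productive small-ring closure from a C3 carbene and high dilution should secure this.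

Step 13
Reactants: 23 (3S,3aS,5S,6S)-5-(2-hydroxypropan-2-yl)-3,8-dimethyl-3,3a,4,5,6,7-hexahydroazulen-6-ol
Product: 24 (3S,3aS,5S,6S)-5-(2-hydroxypropan-2-yl)-3,8-dimethyl-1,2,3,3a,4,5,6,7-octahydroazulen-6-ol
Conditions: 2-nitrobenzenesulfonohydrazide, NEt3, CH2Cl2, rt
Reagents that add atoms: none
Why: Diimide transfers hydrogen syn to the unhindered cis-disubstituted C2=C3 bond only, because the tetrasubstituted C1=C10 bond is too hindered for this concerted reduction, and no stereocentre is created.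

Step 14
Reactants: 24 (3S,3aS,5S,6S)-5-(2-hydroxypropan-2-yl)-3,8-dimethyl-1,2,3,3a,4,5,6,7-octahydroazulen-6-ol; 25 (E)-4-acetoxycinnamic acid
Product: 26 (3S,3aS,5S,6S)-5-(2-hydroxypropan-2-yl)-3,8-dimethyl-1,2,3,3a,4,5,6,7-octahydroazulen-6-yl (E)-3-(4-acetoxyphenyl)prop-2-enoate
Conditions: EDC·HCl, DMAP, CH2Cl2, 0 °C to rt
Reagents that add atoms: none
Why: Steglich esterification acylates the secondary C8 hydroxyl with retention while the tertiary C11 hydroxyl is too hindered to react, and the acetate keeps the phenol from competing.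

Step 15
Reactants: 26 (3S,3aS,5S,6S)-5-(2-hydroxypropan-2-yl)-3,8-dimethyl-1,2,3,3a,4,5,6,7-octahydroazulen-6-yl (E)-3-(4-acetoxyphenyl)prop-2-enoate
Product: 27 (3S,3aS,5S,6S)-5-(2-hydroxypropan-2-yl)-3,8-dimethyl-1,2,3,3a,4,5,6,7-octahydroazulen-6-yl (E)-3-(4-hydroxyphenyl)prop-2-enoate
Conditions: pyrrolidine (2 equiv), CH2Cl2, 0 °C
Reagents that add atoms: none
Why: Aryl acetates undergo aminolysis far faster than the hindered secondary cinnamate, so pyrrolidine should free the phenol selectively.

**Compound list**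

1 | but-2-yn-1-ol | CC#CCO | starting material
2 | sodium 2,2-bis(2-methoxyethoxy)-3-methyl-2,5-dihydro-1,2-oxaaluminol-2-uide (alkenylaluminate chelate) | CC1=CCO[Al-]1(OCCOC)OCCOC.[Na+] | intermediate
3 | (Z)-3-iodobut-2-en-1-ol | C/C(I)=C/CO | intermediate
4 | allyl (Z)-3-iodobut-2-enyl ether | C/C(I)=C/COCC=C | intermediate
5 | ethyl (R)-4-chloro-3-hydroxybutanoate | CCOC(=O)C[C@@H](O)CCl | starting material
6 | ethyl (R)-3,4-epoxybutanoate | CCOC(=O)C[C@@H]1CO1 | intermediate
7 | (Z)-4-(allyloxy)but-2-en-2-ylmagnesium chloride | C/C([Mg]Cl)=C/COCC=C | intermediate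
8 | ethyl (3S,5Z)-7-(allyloxy)-3-hydroxy-5-methylhept-5-enoate | CCOC(=O)C[C@@H](O)C/C(C)=C\COCC=C | intermediate
9 | pent-3-yn-2-one | CC(=O)C#CC | starting material
10 | (S)-pent-3-yn-2-ol | C[C@H](O)C#CC | intermediate
11 | (2S,3Z)-pent-3-en-2-ol | C[C@H](O)/C=C\C | intermediate
12 | (2S,3Z)-pent-3-en-2-yl acrylate | C=CC(=O)O[C@@H](C)/C=C\C | intermediate
13 | dilithium alkoxide enolate (dianion) of 8 | [Li]OC(OCC)=C[C@@H](O[Li])C/C(C)=C\COCC=C | intermediate
14 | dilithium Michael adduct of 13 and 12 (C8 alkoxide, Z(O) enolate of the pentenyl ester) | [Li]O/C(O[C@@H](C)/C=C\C)=C\C[C@H](C(=O)OCC)[C@@H](O[Li])C/C(C)=C\COCC=C | intermediate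
15 | bis(triethylsilyl) derivative of 14 (C8 silyl ether, silyl ketene acetal) | CC[Si](CC)(CC)O/C(O[C@@H](C)/C=C\C)=C\C[C@H](C(=O)OCC)[C@@H](O[Si](CC)(CC)CC)C/C(C)=C\COCC=C | intermediate
16 | triethylsilyl ester of 17 | CC[Si](CC)(CC)OC(=O)[C@H]([C@@H](C)/C=C/C)C[C@H](C(=O)OCC)[C@@H](O[Si](CC)(CC)CC)C/C(C)=C\COCC=C | intermediate
17 | (2S,4S,5S,7Z)-9-(allyloxy)-4-(ethoxycarbonyl)-7-methyl-2-[(2S,3E)-pent-3-en-2-yl]-5-(triethylsilyloxy)non-7-enoic acid | OC(=O)[C@H]([C@@H](C)/C=C/C)C[C@H](C(=O)OCC)[C@@H](O[Si](CC)(CC)CC)C/C(C)=C\COCC=C | intermediate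
18 | (2S,4S,5S,7Z)-9-(allyloxy)-4-(2-hydroxypropan-2-yl)-7-methyl-2-[(2S,3E)-pent-3-en-2-yl]-5-(triethylsilyloxy)non-7-enoic acid | OC(=O)[C@H]([C@@H](C)/C=C/C)C[C@H](C(C)(C)O)[C@@H](O[Si](CC)(CC)CC)C/C(C)=C\COCC=C | intermediate
19 | (2S,4S,5S,7Z)-9-(allyloxy)-5-hydroxy-4-(2-hydroxypropan-2-yl)-7-methyl-2-[(2S,3E)-pent-3-en-2-yl]non-7-enoic acid | OC(=O)[C@H]([C@@H](C)/C=C/C)C[C@H](C(C)(C)O)[C@@H](O)C/C(C)=C\COCC=C | intermediate
20 | (3S,5S,6S)-6-[(2Z)-4-(allyloxy)-2-methylbut-2-enyl]-5-(2-hydroxypropan-2-yl)-3-[(2S,3E)-pent-3-en-2-yl]tetrahydropyran-2-one | O=C1O[C@@H](C/C(C)=C\COCC=C)[C@@H](C(C)(C)O)C[C@H]1[C@@H](C)/C=C/C | intermediate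
21 | (3S,5S,6S)-6-[(2Z)-4-(allyloxy)-2-methylbut-2-enyl]-5-(2-hydroxypropan-2-yl)-3-[(2S,3E)-pent-3-en-2-yl]tetrahydropyran-2-ol (both anomers) | OC1O[C@@H](C/C(C)=C\COCC=C)[C@@H](C(C)(C)O)C[C@H]1[C@@H](C)/C=C/C | intermediate
22 | (3S,4S,6Z)-8-(allyloxy)-3-[(2S,3S,4E)-2-ethynyl-3-methylhex-4-enyl]-2,6-dimethyloct-6-ene-2,4-diol | C#C[C@H]([C@@H](C)/C=C/C)C[C@H](C(C)(C)O)[C@@H](O)C/C(C)=C\COCC=C | intermediate
23 | (3S,3aS,5S,6S)-5-(2-hydroxypropan-2-yl)-3,8-dimethyl-3,3a,4,5,6,7-hexahydroazulen-6-ol | CC1=C2C=C[C@H](C)[C@@H]2C[C@H](C(C)(C)O)[C@@H](O)C1 | intermediate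
24 | (3S,3aS,5S,6S)-5-(2-hydroxypropan-2-yl)-3,8-dimethyl-1,2,3,3a,4,5,6,7-octahydroazulen-6-ol | CC1=C2CC[C@H](C)[C@@H]2C[C@H](C(C)(C)O)[C@@H](O)C1 | intermediate
25 | (E)-4-acetoxycinnamic acid | CC(=O)Oc1ccc(/C=C/C(=O)O)cc1 | starting material
26 | (3S,3aS,5S,6S)-5-(2-hydroxypropan-2-yl)-3,8-dimethyl-1,2,3,3a,4,5,6,7-octahydroazulen-6-yl (E)-3-(4-acetoxyphenyl)prop-2-enoate | CC1=C2CC[C@H](C)[C@@H]2C[C@H](C(C)(C)O)[C@@H](OC(=O)/C=C/c2ccc(OC(C)=O)cc2)C1 | intermediate
27 | (3S,3aS,5S,6S)-5-(2-hydroxypropan-2-yl)-3,8-dimethyl-1,2,3,3a,4,5,6,7-octahydroazulen-6-yl (E)-3-(4-hydroxyphenyl)prop-2-enoate | CC1=C2CC[C@H](C)[C@@H]2C[C@H](C(C)(C)O)[C@@H](OC(=O)/C=C/c2ccc(O)cc2)C1 | target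

**Step count and risks**

Total step count: 15. Longest linear sequence: 11 steps (1, 2, 4, 8, 9, 10, 11, 12, 13, 14, 15; the branch 5, 6, 7, 8–15 is equally long).

Steps most likely to fail:

Step 12. The catalyst may load at the terminal alkyne or at the propenyl olefin instead of the relay terminus. The five-membered ring would then close first, and the sequence would stall before the tetrasubstituted bond is made. Fallback, from 22 back to 23: the C1–C10 bond is made by π-acid catalysis instead of by a ruthenium alkylidene. PtCl2 in toluene at 80 °C should effect the skeletal enyne rearrangement (formal enyne metathesis). In it the trisubstituted olefin attacks the activated alkyne, C10 bonds to C1 and the former olefinic CH migrates to C2, giving the monocyclic cycloheptene (1S,5S,7S)-4-[(1E)-3-(allyloxy)prop-1-enyl]-7-(2-hydroxypropan-2-yl)-3-methyl-5-[(2S,3E)-pent-3-en-2-yl]cyclohept-3-en-1-ol F1. Ordinary diene ring-closing metathesis of F1 (second-generation Grubbs catalyst) between the C2 and C3 olefins then closes ring A and gives 23.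

Step 8. The acrylate may oligomerize, the C8 alkoxide may lactonize onto the new ester before silylation, or the enolate geometry may erode and give C5 epimers. Fallback, from 8 (with 12) back to 17: the tandem is split into discrete, individually known operations. The conjugate addition of 13 to 12 is quenched at −78 °C with acetic acid to give the hydroxy diester ethyl (2S,3S,5Z)-7-(allyloxy)-3-hydroxy-5-methyl-2-{3-oxo-3-[(2S,3Z)-pent-3-en-2-yloxy]propyl}hept-5-enoate F2. The C8 hydroxyl is silylated (Et3SiOTf, 2,6-lutidine) to the triethylsilyl ether F3. A classical Ireland–Claisen rearrangement follows: enolisation of the unhindered C5 methylene with LiN(i-Pr)2 in THF–DMPU (Z(O) enolate by deprotonation), trapping with Et3SiCl and warming. This should give 16 and, after aqueous work-up, 17.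

Step 11. The lactol may open sluggishly, and the base may epimerize C5 through the aldehyde form. Fallback, from 21 back to 22: olefination and elimination replace the diazophosphonate homologation. Wittig chloromethylenation of the lactol (Ph3P=CHCl from (chloromethyl)triphenylphosphonium chloride and NaN(SiMe3)2) should give the chloroalkene (3S,4S,6Z)-8-(allyloxy)-3-[(2S,3S,4E)-2-(2-chloroethenyl)-3-methylhex-4-enyl]-2,6-dimethyloct-6-ene-2,4-diol F4. Dehydrochlorination of F4 with excess LiN(i-Pr)2 at −78 °C then gives 22.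

Further compounds
F1 | step 12 | (1S,5S,7S)-4-[(1E)-3-(allyloxy)prop-1-enyl]-7-(2-hydroxypropan-2-yl)-3-methyl-5-[(2S,3E)-pent-3-en-2-yl]cyclohept-3-en-1-ol | CC1=C(/C=C/COCC=C)[C@H]([C@@H](C)/C=C/C)C[C@H](C(C)(C)O)[C@@H](O)C1
F2 | step 8 | ethyl (2S,3S,5Z)-7-(allyloxy)-3-hydroxy-5-methyl-2-{3-oxo-3-[(2S,3Z)-pent-3-en-2-yloxy]propyl}hept-5-enoate | CCOC(=O)[C@@H](CCC(=O)O[C@@H](C)/C=C\C)[C@@H](O)C/C(C)=C\COCC=C
F3 | step 8 | ethyl (2S,3S,5Z)-7-(allyloxy)-5-methyl-2-{3-oxo-3-[(2S,3Z)-pent-3-en-2-yloxy]propyl}-3-(triethylsilyloxy)hept-5-enoate | CCOC(=O)[C@@H](CCC(=O)O[C@@H](C)/C=C\C)[C@@H](O[Si](CC)(CC)CC)C/C(C)=C\COCC=C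
F4 | step 11 | (3S,4S,6Z)-8-(allyloxy)-3-[(2S,3S,4E)-2-(2-chloroethenyl)-3-methylhex-4-enyl]-2,6-dimethyloct-6-ene-2,4-diol (E/Z mixture at the chloroalkene) | ClC=C[C@H]([C@@H](C)/C=C/C)C[C@H](C(C)(C)O)[C@@H](O)C/C(C)=C\COCC=C
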